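The trap in these curves is to take the bend for the end: by 60 min the alder run looks stopped, yet the slowing has a pace of its own, and that pace can be read.

| flask | starting material | partner | free catalyst | time |
|---|---|---|---|---|
| alder | 0.400 M | 0.600 M | 0.00200 M |  |
| maple | 0.600 M | 0.600 M | 0.00200 M |  |
| cedar | 0.400 M | 0.600 M | 0.00600 M |  |
| larch | 0.400 M | 1.80 M | 0.00200 M |  |
| ash | 0.400 M | 0.600 M | 0.00200 M | 360 min |

| alder run: time / min | alder run: [product] / M | maple run: time / min | maple run: [product] / M | cedar run: time / min | cedar run: [product] / M | larch run: time / min | larch run: [product] / M |
|---|---|---|---|---|---|---|---|
| 12 | 0.1799 | 12 | 0.2507 | 12 | 0.2566 | 12 | 0.2940 |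
| 24 | 0.2384 | 24 | 0.3269 | 24 | 0.3135 | 24 | 0.3435 |
| 36 | 0.2709 | 36 | 0.3646 | 36 | 0.3366 | 36 | 0.3630 |
| 48 | 0.2905 | 48 | 0.3862 | 48 | 0.3521 | 48 | 0.3742 |
| 60 | 0.3018 | 60 | 0.3980 | 60 | 0.3611 | 60 | 0.3801 |

(readings scatter by 0.001 M)

* order of the initial rate in [free catalyst], near the charge of the alder run, the rate being that where two percent of its starting material are product
* order of the initial rate in [starting material], near the charge of the alder run, the rate being that where two percent of its starting material are product (one fixed amount of product, the same in the runs compared)
* product in the ash run at 360 min, as a share of the starting material charged

- Overall: starting material + partner -> product, with free catalyst as catalyst.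
- Constant volume, constant temperature.
- Readings of a species count what is bound in complexes too.
- "The second partner" is partner.
- An order is taken over about fifteen percent of the charge, up and down.

I followed the rate and split it in two. Over the first 12 min alder made product at 0.0150 M min⁻¹, and over its last interval at 9.42 × 10⁻⁴ M min⁻¹, a fall by a factor of 15.9. I wrote the rate as remaining starting material divided by a clock, the pseudo-first-order time constant, read from each interval as its length over the logarithm of the remainder's fall. That clock lengthened from 20.1 min to 110 min, a factor of 5.48. The thinning of the starting material gave the other 2.90, so the clock slowed the flask more than the thinning did.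

The interval from 24 min to 36 min had a clock of 53.4 min. Between it and the last interval the clock's gain, taken over the run time that passed, came to 2.36, and I called this ratio the stretch. The early end is read directly, and I joined the far end to it by assuming a steady stretch. From a clock of 124 min at 60 min, the logarithm of the remainder falls by a further 0.805 up to 360 min. The ash run has the alder charge, so I reckoned 89.0% product. That figure is soft, since the last interval gained 0.0113 M against a scatter of 0.001 M in each reading.

The forecast gave 0.62 and 0.92 for the orders and 83% for the ash run, lower than my figure. It judged that “death looks first-order in time”.

The flask gave orders of 0.64 and 1.0, and 88.4% in the ash run.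

    2 free catalyst ⇌ catalyst dimer, settled at all times (1600 M⁻¹)
    free catalyst + starting material + partner → product + free catalyst (204.0 M⁻² min⁻¹)
    free catalyst + partner ⇌ idle catalyst-reagent complex, settled at all times (0.6670 M⁻¹)
    2 partner → lost reagent (0.03900 M⁻¹ min⁻¹)

That is 5.4 percentage points above the forecast, with my figure at 89.0%. The turnover step ran while starting material and partner were both there, and beside it pairs of partner went to lost reagent, with a first half-life by that step alone of 21.4 min at the alder charge. In the cedar run the first two intervals gave clocks of 11.7 min and 23.7 min, a stretch of 1.00. With a starting clock of 7.14 min from its early rate, that stretch puts half the charge turned at 7.15 min, and the cedar run reached it at 6.88 min.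

The data stem from a simulated flask for an exercise, noise included.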